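Ring C contains the carbonyl carbon C4 flanked by aromatic C4a and vinylic C3, and the neighbouring aromatic carbon C8a carries O1. An aryl iodide with an ortho hydroxyl, carbon monoxide and a terminal alkyne therefore supply all six ring atoms, and the disconnection cuts C4a–C4, C4–C3 and O1–C2. One palladium-catalysed carbonylative alkynylation–cyclization joins 2-iodo-3,5-dimethoxyphenol, CO and 1-ethynyl-2,3,4-trimethoxybenzene and closes ring C with every ring A and ring B methoxy group in place. The parent phenol, 3,5-dimethoxyphenol, is symmetric, so both ortho positions are the same for iodination. The C3 and C8 oxygens and the free 5-hydroxyl follow by established flavone chemistry.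

Key step: step 3

Remark: the target has no stereocentre; the only stereogenic species, epoxide 10, is racemic and is consumed in the flask in which it forms.

Step 1
Reactants: 1 3,5-dimethoxyphenol
Product: 2 2-iodo-3,5-dimethoxyphenol
Conditions: NIS (1.0 equiv), CH2Cl2, −20 → 0 °C, dark
Reagents that add atoms: N-iodosuccinimide, O=C1CCC(=O)N1I
Why: Electrophilic aromatic iodination in which the two positions ortho to the hydroxyl are equivalent by symmetry and less crowded than C4 between the two methoxy groups, so mono-iodination at C2 should predominate and the para isomer is removed by chromatography.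

Step 2
Reactants: 3 2,3,4-trimethoxybenzaldehyde; 4 dimethyl (1-diazo-2-oxopropyl)phosphonate
Product: 5 1-ethynyl-2,3,4-trimethoxybenzene
Conditions: K2CO3 (2 equiv), MeOH, 0 °C → rt
Reagents that add atoms: none
Why: Ohira–Bestmann homologation, in which methanolysis of 4 releases dimethyl (diazomethyl)phosphonate, its anion adds to the aldehyde, and the diazoalkene left after loss of dimethyl phosphate expels nitrogen and undergoes a 1,2-hydrogen shift to the terminal alkyne.

Step 3
Reactants: 2 2-iodo-3,5-dimethoxyphenol; 5 1-ethynyl-2,3,4-trimethoxybenzene; 6 carbon monoxide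
Product: 9 5,7-dimethoxy-2-(2,3,4-trimethoxyphenyl)-4H-chromen-4-one, via ortho-hydroxyaryl ynone 7 (not isolated), via diethylamino enaminone 8 (not isolated)
Conditions: PdCl2(PPh3)2 (5 mol %), CO (20 bar), Et2NH (solvent), 120 °C, autoclave
Reagents that add atoms: none
Why: PdCl2(PPh3)2 is reduced in situ to zerovalent palladium, which inserts into the C–I bond of 2; CO insertion gives the aroylpalladium species, and amine-assisted transfer of the acetylide from 5 followed by reductive elimination forms C4a–C4 and C4–C3 in ynone 7. Diethylamine then adds to the ynone at the aryl-bearing carbon to give enaminone 8, and the phenol oxygen attacks that same carbon with loss of the amine, forming O1–C2. The closest known reaction type is the palladium-catalysed carbonylative Sonogashira-type coupling and annulation of ortho-iodophenols with terminal arylacetylenes to flavones. Ring C closes by a 6-endo addition–elimination on the enaminone, which is why the flavone and not the 5-exo aurone should result. No stereocentre is formed. The step needs carbonylative over direct alkynylation, which CO pressure, the absence of copper and the fast CO uptake of the electron-rich, doubly ortho-substituted arylpalladium species should secure, and alkynyl transfer over amide formation, which the crowding around the aroylpalladium centre should favour.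

Step 4
Reactants: 9 5,7-dimethoxy-2-(2,3,4-trimethoxyphenyl)-4H-chromen-4-one
Product: 11 3-hydroxy-5,7-dimethoxy-2-(2,3,4-trimethoxyphenyl)-4H-chromen-4-one, via flavone epoxide 10 (not isolated)
Conditions: DMDO (acetone solution, excess, in portions), CH2Cl2, 0 °C → rt; then p-TsOH·H2O (cat.), CH2Cl2, rt
Reagents that add atoms: dimethyldioxirane, CC1(C)OO1
Why: Dioxirane epoxidation of the C2=C3 bond gives the racemic cis-fused epoxide 10, which under acid catalysis opens at C2 to the cation stabilised by O1 and the aryl group and loses H3 to give the flavonol (epoxide-to-enol isomerisation), so both stereocentres of 10 disappear.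

Step 5
Reactants: 11 3-hydroxy-5,7-dimethoxy-2-(2,3,4-trimethoxyphenyl)-4H-chromen-4-one
Product: 12 3,5,7-trimethoxy-2-(2,3,4-trimethoxyphenyl)-4H-chromen-4-one
Conditions: MeI, K2CO3, acetone, reflux
Reagents that add atoms: iodomethane, CI
Why: Williamson O-methylation of the acidic enolic 3-hydroxyl, which is the only free hydroxyl in 11.

Step 6
Reactants: 12 3,5,7-trimethoxy-2-(2,3,4-trimethoxyphenyl)-4H-chromen-4-one
Product: 13 5-hydroxy-3,7-dimethoxy-2-(2,3,4-trimethoxyphenyl)-4H-chromen-4-one
Conditions: BCl3 (1.2 equiv), CH2Cl2, −78 → 0 °C; then H2O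
Reagents that add atoms: none
Why: Chelation-controlled Lewis acid ether cleavage, in which BCl3 bridges the C4 carbonyl and the peri 5-methoxy oxygen in a six-membered chelate, chloride removes that methyl group, and the resulting boron chelate occupies the carbonyl so that the 3-methoxy and ring B methoxy groups should survive at low temperature until water frees the phenol.

Step 7
Reactants: 13 5-hydroxy-3,7-dimethoxy-2-(2,3,4-trimethoxyphenyl)-4H-chromen-4-one
Product: 15 5,8-dihydroxy-3,7-dimethoxy-2-(2,3,4-trimethoxyphenyl)-4H-chromen-4-one, via potassium aryl sulfate 14 (not isolated)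
Conditions: K2S2O8 (1.1 equiv), aq KOH, pyridine, 15–20 °C; then aq HCl, 90 °C, Ar
Reagents that add atoms: potassium peroxodisulfate, [K+].[K+].[O-]S(=O)(=O)OOS(=O)(=O)[O-]
Why: Elbs persulfate oxidation, in which the 5-phenoxide attacks a peroxide oxygen of peroxodisulfate through its para carbon C8 to give aryl sulfate 14, whose acid hydrolysis under argon releases the 8-hydroxyl; this para-hydroxylation is established for 5-hydroxy-3,7-dimethoxyflavones.

Compound list
1 | 3,5-dimethoxyphenol | COc1cc(O)cc(OC)c1 | starting material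
2 | 2-iodo-3,5-dimethoxyphenol | COc1cc(O)c(I)c(OC)c1 | intermediate
3 | 2,3,4-trimethoxybenzaldehyde | COc1ccc(C=O)c(OC)c1OC | starting material
4 | dimethyl (1-diazo-2-oxopropyl)phosphonate | COP(=O)(OC)C(=[N+]=[N-])C(C)=O | starting material
5 | 1-ethynyl-2,3,4-trimethoxybenzene | C#Cc1ccc(OC)c(OC)c1OC | intermediate
6 | carbon monoxide | [C-]#[O+] | starting material
7 | 1-(2-hydroxy-4,6-dimethoxyphenyl)-3-(2,3,4-trimethoxyphenyl)prop-2-yn-1-one (ynone, not isolated) | COc1cc(O)c(C(=O)C#Cc2ccc(OC)c(OC)c2OC)c(OC)c1 | intermediate
8 | (E)-3-(diethylamino)-1-(2-hydroxy-4,6-dimethoxyphenyl)-3-(2,3,4-trimethoxyphenyl)prop-2-en-1-one (enaminone, not isolated; drawn as the E isomer, either geometry can close the ring) | CCN(CC)/C(=C/C(=O)c1c(O)cc(OC)cc1OC)c1ccc(OC)c(OC)c1OC | intermediate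
9 | 5,7-dimethoxy-2-(2,3,4-trimethoxyphenyl)-4H-chromen-4-one | COc1ccc(-c2cc(=O)c3c(OC)cc(OC)cc3o2)c(OC)c1OC | intermediate
10 | racemic cis-2,3-epoxide of 9: 2,3-epoxy-5,7-dimethoxy-2-(2,3,4-trimethoxyphenyl)chroman-4-one (flavone numbering; one enantiomer drawn, not isolated) | O=C1c2c(OC)cc(OC)cc2O[C@]3(c4ccc(OC)c(OC)c4OC)O[C@H]13 | intermediate
11 | 3-hydroxy-5,7-dimethoxy-2-(2,3,4-trimethoxyphenyl)-4H-chromen-4-one | COc1ccc(-c2oc3cc(OC)cc(OC)c3c(=O)c2O)c(OC)c1OC | intermediate
12 | 3,5,7-trimethoxy-2-(2,3,4-trimethoxyphenyl)-4H-chromen-4-one | COc1ccc(-c2oc3cc(OC)cc(OC)c3c(=O)c2OC)c(OC)c1OC | intermediate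
13 | 5-hydroxy-3,7-dimethoxy-2-(2,3,4-trimethoxyphenyl)-4H-chromen-4-one | COc1ccc(-c2oc3cc(OC)cc(O)c3c(=O)c2OC)c(OC)c1OC | intermediate
14 | potassium 5-hydroxy-3,7-dimethoxy-4-oxo-2-(2,3,4-trimethoxyphenyl)-4H-chromen-8-yl sulfate (not isolated) | COc1ccc(-c2oc3c(OS(=O)(=O)[O-])c(OC)cc(O)c3c(=O)c2OC)c(OC)c1OC.[K+] | intermediate
15 | 5,8-dihydroxy-3,7-dimethoxy-2-(2,3,4-trimethoxyphenyl)-4H-chromen-4-one (5,8-dihydroxy-3,7,2',3',4'-pentamethoxyflavone) | COc1ccc(-c2oc3c(O)c(OC)cc(O)c3c(=O)c2OC)c(OC)c1OC | target

Total step count: 7. Longest linear sequence: 6 steps (steps 1, 3, 4, 5, 6 and 7 from 3,5-dimethoxyphenol); step 2 is a one-step branch that joins at step 3.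

Steps most likely to fail

1. Step 3 (key step). Several processes could compete:
- capture of the aroylpalladium intermediate by diethylamine (amide formation);
- copper-free direct alkynylation followed by closure to a 2-arylbenzofuran;
- 5-exo closure of the ynone;
- slow oxidative addition into the hindered, electron-rich C–I bond.

Fallback: the route sets out from aldehyde 3, which is condensed with commercial 2'-hydroxy-4',6'-dimethoxyacetophenone (KOH, EtOH, rt, Claisen–Schmidt condensation) to give the chalcone (E)-1-(2-hydroxy-4,6-dimethoxyphenyl)-3-(2,3,4-trimethoxyphenyl)prop-2-en-1-one F1. Oxidative cyclization of the chalcone with catalytic I2 in DMSO at 130 °C should then give the flavone, and the route is rejoined at compound 9.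

2. Step 7. Several processes could limit the oxidation:
- slow reaction of the strongly chelated 5-phenoxide with peroxodisulfate;
- competing attack at C6;
- further oxidation of the product quinol;
- alkaline opening of ring C.

Fallback: the route sets out from compound 12, because fully O-alkylated 5,7-dioxygenated flavones are halogenated at C8.
- Iodination (NIS, catalytic TFA, MeCN, rt) should give 8-iodo-3,5,7-trimethoxy-2-(2,3,4-trimethoxyphenyl)-4H-chromen-4-one F2.
- Miyaura borylation (B2pin2, PdCl2(dppf), KOAc, dioxane, 90 °C) should give the pinacol boronate 3,5,7-trimethoxy-8-(4,4,5,5-tetramethyl-1,3,2-dioxaborolan-2-yl)-2-(2,3,4-trimethoxyphenyl)-4H-chromen-4-one F3.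
- Oxidation of the C–B bond (NaBO3·4H2O, THF–H2O, rt) should give 8-hydroxy-3,5,7-trimethoxy-2-(2,3,4-trimethoxyphenyl)-4H-chromen-4-one F4.
- Chelation-controlled 5-O-demethylation with BCl3 (2.5 equiv, CH2Cl2, −78 → 0 °C; then H2O), as in step 6, returns to the route at target 15.

3. Step 1. Iodination could go para to the hydroxyl (C4, between the methoxy groups) or occur twice, which would erode the supply of the key-step precursor.

Fallback: the route sets out from phenol 1 and fixes the position by directed metalation instead of electrophilic substitution.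
- Carbamoylation (ClCONEt2, K2CO3, MeCN, reflux) gives 3,5-dimethoxyphenyl N,N-diethylcarbamate F5.
- Ortho-lithiation between the carbamate and the adjacent methoxy group (sec-butyllithium, TMEDA, THF, −78 °C) followed by I2 gives 2-iodo-3,5-dimethoxyphenyl N,N-diethylcarbamate F6.
- Hydrolysis (NaOH, EtOH, reflux; then acidification) returns to the route at compound 2.

Further compounds
F1 | step 3 | (E)-1-(2-hydroxy-4,6-dimethoxyphenyl)-3-(2,3,4-trimethoxyphenyl)prop-2-en-1-one | COc1cc(O)c(C(=O)/C=C/c2ccc(OC)c(OC)c2OC)c(OC)c1
F2 | step 7 | 8-iodo-3,5,7-trimethoxy-2-(2,3,4-trimethoxyphenyl)-4H-chromen-4-one | COc1ccc(-c2oc3c(I)c(OC)cc(OC)c3c(=O)c2OC)c(OC)c1OC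
F3 | step 7 | 3,5,7-trimethoxy-8-(4,4,5,5-tetramethyl-1,3,2-dioxaborolan-2-yl)-2-(2,3,4-trimethoxyphenyl)-4H-chromen-4-one | COc1ccc(-c2oc3c(B4OC(C)(C)C(C)(C)O4)c(OC)cc(OC)c3c(=O)c2OC)c(OC)c1OC
F4 | step 7 | 8-hydroxy-3,5,7-trimethoxy-2-(2,3,4-trimethoxyphenyl)-4H-chromen-4-one | COc1ccc(-c2oc3c(O)c(OC)cc(OC)c3c(=O)c2OC)c(OC)c1OC
F5 | step 1 | 3,5-dimethoxyphenyl N,N-diethylcarbamate | CCN(CC)C(=O)Oc1cc(OC)cc(OC)c1
F6 | step 1 | 2-iodo-3,5-dimethoxyphenyl N,N-diethylcarbamate | CCN(CC)C(=O)Oc1cc(OC)cc(OC)c1I
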